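**Retrosynthetic overview**

- The strategy rests on ring A, whose six carbons are all substituted: C1 and C4 are the quinone carbonyls, C2 carries OMe, C3 methyl, C5 the free OH and C6 the tridecyl tether. C1/C6/C5/C4 map onto a squaric ester and C2/C3 onto a 1-methoxypropen-2-yl unit.
- Ring A comes from hydroquinone 20, made by thermal ring expansion of 4-alkenyl-4-hydroxycyclobutenone 17 (forms C1–C2, closes ring A). A tert-butyl ether at C5 and a methyl ether at C2 keep the two oxygens distinct.
- 17 comes from cyclobutenedione 13 and alkenyllithium 16 (from 2-bromo-1,1-dimethoxypropane); 13 comes from di-tert-butyl squarate and the C13 Grignard reagent 11.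
- 11 comes from benzylic bromide 4 (from 3,5-dihydroxy-4-methylbenzoic acid) and the C12 Grignard reagent 7 (from 12-bromododecan-1-ol) by copper-catalysed sp3–sp3 coupling.
- Ring order: the ring B carbocycle is carried from the start as a dibenzyl resorcinol, ring A is closed in step 10, and ring B is oxidised last (debenzylation, (KSO3)2NO, Thiele–Winter acetoxylation, methanolysis and air).

Key step: step 10

Remark: the elimination in step 8 is expected to give both geometric isomers of 2-bromo-1-methoxypropene; the E isomer is carried on after fractional distillation, and Z material would feed the same hydroquinone 20 because the alkene geometry is erased when ring A aromatises.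
Remark: compounds 12, 17 and 19 are racemic; their single stereocentre is destroyed on the way to 20, and the target is achiral.

**Route**

Step 1
Reactants: 1 3,5-dihydroxy-4-methylbenzoic acid
Product: 2 benzyl 3,5-bis(benzyloxy)-4-methylbenzoate
Conditions: BnBr (3.3 equiv), K2CO3, DMF, 60 °C
Reagents that add atoms: benzyl bromide, BrCc1ccccc1
Why: Williamson etherification of both phenols and O-alkylation of the carboxylate should occur in one operation under carbonate in DMF.

Step 2
Reactants: 2 benzyl 3,5-bis(benzyloxy)-4-methylbenzoate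
Product: 3 [3,5-bis(benzyloxy)-4-methylphenyl]methanol
Conditions: LiAlH4, THF, 0 °C to rt; then H2O, aq. NaOH
Reagents that add atoms: none
Why: Hydride reduction of the benzyl ester to the primary alcohol leaves the aryl benzyl ethers untouched.

Step 3
Reactants: 3 [3,5-bis(benzyloxy)-4-methylphenyl]methanol
Product: 4 1,3-bis(benzyloxy)-5-(bromomethyl)-2-methylbenzene
Conditions: CBr4, PPh3, CH2Cl2, 0 °C
Reagents that add atoms: carbon tetrabromide, BrC(Br)(Br)Br
Why: The Appel reaction converts the benzylic alcohol to the bromide under neutral conditions that spare the benzyl ethers.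

Step 4
Reactants: 5 12-bromododecan-1-ol
Product: 6 [(12-bromododecyl)oxy](tert-butyl)dimethylsilane
Conditions: t-BuMe2SiCl, imidazole, CH2Cl2, rt
Reagents that add atoms: tert-butyldimethylsilyl chloride, CC(C)(C)[Si](C)(C)Cl
Why: Silylation of the primary alcohol masks the acidic proton so that the bromide can be turned into a Grignard reagent.

Step 5
Reactants: 6 [(12-bromododecyl)oxy](tert-butyl)dimethylsilane; 4 1,3-bis(benzyloxy)-5-(bromomethyl)-2-methylbenzene
Product: 8 ({13-[3,5-bis(benzyloxy)-4-methylphenyl]tridecyl}oxy)(tert-butyl)dimethylsilane, via Grignard reagent 7 (not isolated)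
Conditions: Mg, THF, 45 °C; then 4, Li2CuCl4 (cat.), THF, −20 °C to rt
Reagents that add atoms: none
Why: Copper-catalysed sp3–sp3 cross-coupling of a primary alkyl Grignard reagent with a benzylic bromide (Kochi-type coupling) should give the C13 chain, the silyl and benzyl ethers being inert.

Step 6
Reactants: 8 ({13-[3,5-bis(benzyloxy)-4-methylphenyl]tridecyl}oxy)(tert-butyl)dimethylsilane
Product: 9 1,3-bis(benzyloxy)-5-(13-bromotridecyl)-2-methylbenzene
Conditions: Ph3PBr2 (preformed from PPh3 and Br2, slight excess of PPh3), CH2Cl2, 0 °C to rt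
Reagents that add atoms: dibromotriphenylphosphorane, BrP(Br)(c1ccccc1)(c1ccccc1)c1ccccc1
Why: Direct conversion of a primary silyl ether to the bromide goes through an alkoxyphosphonium ion and SN2 displacement by bromide, while the far less nucleophilic aryl benzyl ether oxygens should not react.

Step 7
Reactants: 9 1,3-bis(benzyloxy)-5-(13-bromotridecyl)-2-methylbenzene; 10 di-tert-butyl squarate
Product: 13 3-{13-[3,5-bis(benzyloxy)-4-methylphenyl]tridecyl}-4-tert-butoxycyclobut-3-ene-1,2-dione, via Grignard reagent 11 (not isolated), via bromomagnesium alkoxide 12 (not isolated)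
Conditions: Mg, THF, 50 °C; then 10, THF, −78 °C; then (CF3CO)2O, −78 to 0 °C; aq. NaHCO3
Reagents that add atoms: none
Why: 1,2-Addition of the Grignard reagent to one squarate carbonyl, then trifluoroacetylation of the tertiary alkoxide, should trigger ionisation and loss of tert-butyl from the vinylogous oxocarbenium ion, which unveils the second carbonyl (the standard squarate-to-cyclobutenedione transposition).

Step 8
Reactants: 14 2-bromo-1,1-dimethoxypropane
Product: 15 (E)-2-bromo-1-methoxyprop-1-ene
Conditions: Me3SiOTf, iPr2NEt, CH2Cl2, −20 °C to rt; fractional distillation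
Reagents that add atoms: none
Why: Me3SiOTf ionises the acetal to an oxocarbenium ion that the hindered amine deprotonates at C2 (acetal-to-enol-ether elimination), the bromine staying on the new alkene.

Step 9
Reactants: 15 (E)-2-bromo-1-methoxyprop-1-ene; 13 3-{13-[3,5-bis(benzyloxy)-4-methylphenyl]tridecyl}-4-tert-butoxycyclobut-3-ene-1,2-dione
Product: 17 racemic 2-{13-[3,5-bis(benzyloxy)-4-methylphenyl]tridecyl}-3-tert-butoxy-4-hydroxy-4-[(E)-1-methoxyprop-1-en-2-yl]cyclobut-2-en-1-one, via alkenyllithium 16 (not isolated)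
Conditions: t-BuLi (2 equiv), THF/Et2O, −78 °C; then 13, THF, −78 °C; aq. NH4Cl at −78 °C
Reagents that add atoms: none
Why: Bromine–lithium exchange with retention of alkene geometry gives 16, which should add 1,2 to the carbonyl of 13 flanked by the tert-butoxy-bearing carbon, the other carbonyl being deactivated as a vinylogous ester; the carbinol centre forms as a racemate and needs no control.

Step 10
Reactants: 17 racemic 2-{13-[3,5-bis(benzyloxy)-4-methylphenyl]tridecyl}-3-tert-butoxy-4-hydroxy-4-[(E)-1-methoxyprop-1-en-2-yl]cyclobut-2-en-1-one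
Product: 20 2-{13-[3,5-bis(benzyloxy)-4-methylphenyl]tridecyl}-3-tert-butoxy-6-methoxy-5-methylbenzene-1,4-diol, via dienylketene 18 (not isolated), via cyclohexadienone 19 (not isolated)
Conditions: toluene (degassed), 110 °C, argon
Reagents that add atoms: none
Why: Heating should open the C1–C4 bond of cyclobutenone 17 in a conrotatory four-electron electrocyclic reaction in which the C4 hydroxyl, the stronger donor, rotates outward, so that dienylketene 18 forms with the methoxypropenyl group cis to the ketene. A six-electron disrotatory electrocyclisation then joins the ketene carbon (ring A C1) to the methoxy-bearing alkene terminus (ring A C2) and closes the six-membered ring as cyclohexa-2,4-dienone 19, whose enolisation gives hydroquinone 20; the closest known reaction type is the Moore rearrangement of 4-alkenyl-4-hydroxycyclobutenones made from squaric esters. Ring A is thus closed in a 6π electrocyclic mode with every substituent placed by construction: tether and tert-butoxy from the squarate half, methyl and methoxy from the alkenyl half. No stereocentre remains, because the carbinol carbon of racemic 17 becomes sp2 and the transient sp3 carbon of 19 is lost on aromatisation. The step needs outward rotation of the hydroxyl, which torquoselectivity of the donor group secures, and an unhindered alkene terminus, which the E geometry provides by placing hydrogen and not methoxy inside; the neutral degassed medium should keep the tert-butyl ether and the air-sensitive hydroquinone intact.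

Step 11
Reactants: 20 2-{13-[3,5-bis(benzyloxy)-4-methylphenyl]tridecyl}-3-tert-butoxy-6-methoxy-5-methylbenzene-1,4-diol
Product: 21 2-tert-butoxy-3-[13-(3,5-dihydroxy-4-methylphenyl)tridecyl]-5-methoxy-6-methylbenzene-1,4-diol
Conditions: H2 (1 atm), 10% Pd/C, EtOAc/EtOH, rt
Reagents that add atoms: none
Why: Hydrogenolysis cleaves both aryl benzyl ethers, while the tert-butyl ether, the methyl ether and the hydroquinone are inert and the reducing medium protects ring A from autoxidation.

Step 12
Reactants: 21 2-tert-butoxy-3-[13-(3,5-dihydroxy-4-methylphenyl)tridecyl]-5-methoxy-6-methylbenzene-1,4-diol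
Product: 22 2-tert-butoxy-3-[13-(5-hydroxy-4-methyl-3,6-dioxocyclohexa-1,4-dien-1-yl)tridecyl]-5-methoxy-6-methylcyclohexa-2,5-diene-1,4-dione
Conditions: (KSO3)2NO (excess), KH2PO4 buffer, acetone/H2O, rt
Reagents that add atoms: potassium nitrosodisulfonate, [K+].[K+].[O]N(S(=O)(=O)[O-])S(=O)(=O)[O-]
Why: Teuber oxidation should convert the ring A hydroquinone to the quinone and oxidise the ring B resorcinol para to one hydroxyl (the two para positions are equivalent by symmetry) to the 2-hydroxy-1,4-quinone, the near-neutral buffer sparing the tert-butyl vinylogous ester.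

Step 13
Reactants: 22 2-tert-butoxy-3-[13-(5-hydroxy-4-methyl-3,6-dioxocyclohexa-1,4-dien-1-yl)tridecyl]-5-methoxy-6-methylcyclohexa-2,5-diene-1,4-dione
Product: 24 3-{13-[2-(acetyloxy)-5-methoxy-4-methyl-3,6-dioxocyclohexa-1,4-dien-1-yl]tridecyl}-6-methylbenzene-1,2,4,5-tetrayl tetraacetate, via bis-quinone diacetate 23 (not isolated)
Conditions: Ac2O, conc. H2SO4 (cat.), rt
Reagents that add atoms: acetic anhydride, CC(=O)OC(C)=O
Why: Thiele–Winter acetoxylation adds acetate to the only unsubstituted position of the ring B quinone and acetylates the resulting hydroquinone, while the acid cleaves the tert-butyl vinylogous ester of ring A, whose fully substituted quinone cannot add acetate and is only O-acetylated.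

Step 14
Reactants: 24 3-{13-[2-(acetyloxy)-5-methoxy-4-methyl-3,6-dioxocyclohexa-1,4-dien-1-yl]tridecyl}-6-methylbenzene-1,2,4,5-tetrayl tetraacetate
Product: 26 2,5-dihydroxy-3-methyl-6-[13-(2-hydroxy-5-methoxy-4-methyl-3,6-dioxocyclohexa-1,4-dien-1-yl)tridecyl]cyclohexa-2,5-diene-1,4-dione (CNP0107579.0), via tetrahydroxyarene 25 (not isolated)
Conditions: K2CO3, dry MeOH, rt, argon then air; cold 1 M HCl
Reagents that add atoms: none
Why: Methanolysis of the five acetates followed by autoxidation of the tetrahydroxybenzene should give the 2,5-dihydroxyquinone of ring B, and because methoxide is the only nucleophile present, any exchange at the ring A methyl vinylogous ester returns the same methoxy group.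

**Compound list**

1 | 3,5-dihydroxy-4-methylbenzoic acid | Cc1c(O)cc(C(=O)O)cc1O | starting material
2 | benzyl 3,5-bis(benzyloxy)-4-methylbenzoate | Cc1c(OCc2ccccc2)cc(C(=O)OCc2ccccc2)cc1OCc1ccccc1 | intermediate
3 | [3,5-bis(benzyloxy)-4-methylphenyl]methanol | Cc1c(OCc2ccccc2)cc(CO)cc1OCc1ccccc1 | intermediate
4 | 1,3-bis(benzyloxy)-5-(bromomethyl)-2-methylbenzene | Cc1c(OCc2ccccc2)cc(CBr)cc1OCc1ccccc1 | intermediate
5 | 12-bromododecan-1-ol | OCCCCCCCCCCCCBr | starting material
6 | [(12-bromododecyl)oxy](tert-butyl)dimethylsilane | CC(C)(C)[Si](C)(C)OCCCCCCCCCCCCBr | intermediate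
7 | {12-[(tert-butyldimethylsilyl)oxy]dodecyl}magnesium bromide | CC(C)(C)[Si](C)(C)OCCCCCCCCCCCC[Mg]Br | intermediate
8 | ({13-[3,5-bis(benzyloxy)-4-methylphenyl]tridecyl}oxy)(tert-butyl)dimethylsilane | CC(C)(C)[Si](C)(C)OCCCCCCCCCCCCCc1cc(OCc2ccccc2)c(C)c(OCc2ccccc2)c1 | intermediate
9 | 1,3-bis(benzyloxy)-5-(13-bromotridecyl)-2-methylbenzene | BrCCCCCCCCCCCCCc1cc(OCc2ccccc2)c(C)c(OCc2ccccc2)c1 | intermediate
10 | di-tert-butyl squarate (3,4-di-tert-butoxycyclobut-3-ene-1,2-dione) | CC(C)(C)OC1=C(OC(C)(C)C)C(=O)C1=O | starting material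
11 | {13-[3,5-bis(benzyloxy)-4-methylphenyl]tridecyl}magnesium bromide | Br[Mg]CCCCCCCCCCCCCc1cc(OCc2ccccc2)c(C)c(OCc2ccccc2)c1 | intermediate
12 | bromomagnesium alkoxide of racemic 4-{13-[3,5-bis(benzyloxy)-4-methylphenyl]tridecyl}-2,3-di-tert-butoxy-4-hydroxycyclobut-2-en-1-one | O=C1C(OC(C)(C)C)=C(OC(C)(C)C)C1(O[Mg]Br)CCCCCCCCCCCCCc1cc(OCc2ccccc2)c(C)c(OCc2ccccc2)c1 | intermediate
13 | 3-{13-[3,5-bis(benzyloxy)-4-methylphenyl]tridecyl}-4-tert-butoxycyclobut-3-ene-1,2-dione | O=C1C(=O)C(OC(C)(C)C)=C1CCCCCCCCCCCCCc1cc(OCc2ccccc2)c(C)c(OCc2ccccc2)c1 | intermediate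
14 | 2-bromo-1,1-dimethoxypropane (racemic) | COC(OC)C(C)Br | starting material
15 | (E)-2-bromo-1-methoxyprop-1-ene (bromine trans to methoxy) | CO/C=C(/Br)C | intermediate
16 | (1-methoxyprop-1-en-2-yl)lithium with lithium trans to methoxy (Z by the priority rules) | CO/C=C(/[Li])C | intermediate
17 | racemic 2-{13-[3,5-bis(benzyloxy)-4-methylphenyl]tridecyl}-3-tert-butoxy-4-hydroxy-4-[(E)-1-methoxyprop-1-en-2-yl]cyclobut-2-en-1-one | O=C1C(CCCCCCCCCCCCCc2cc(OCc3ccccc3)c(C)c(OCc3ccccc3)c2)=C(OC(C)(C)C)C1(O)/C(C)=C/OC | intermediate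
18 | (3Z,5E)-2-{13-[3,5-bis(benzyloxy)-4-methylphenyl]tridecyl}-3-tert-butoxy-4-hydroxy-6-methoxy-5-methylhexa-1,3,5-trien-1-one (dienylketene) | O=C=C(CCCCCCCCCCCCCc1cc(OCc2ccccc2)c(C)c(OCc2ccccc2)c1)/C(OC(C)(C)C)=C(/O)\C(C)=C\OC | intermediate
19 | racemic 2-{13-[3,5-bis(benzyloxy)-4-methylphenyl]tridecyl}-3-tert-butoxy-4-hydroxy-6-methoxy-5-methylcyclohexa-2,4-dien-1-one | COC1C(=O)C(CCCCCCCCCCCCCc2cc(OCc3ccccc3)c(C)c(OCc3ccccc3)c2)=C(OC(C)(C)C)C(O)=C1C | intermediate
20 | 2-{13-[3,5-bis(benzyloxy)-4-methylphenyl]tridecyl}-3-tert-butoxy-6-methoxy-5-methylbenzene-1,4-diol | COc1c(C)c(O)c(OC(C)(C)C)c(CCCCCCCCCCCCCc2cc(OCc3ccccc3)c(C)c(OCc3ccccc3)c2)c1O | intermediate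
21 | 2-tert-butoxy-3-[13-(3,5-dihydroxy-4-methylphenyl)tridecyl]-5-methoxy-6-methylbenzene-1,4-diol | COc1c(C)c(O)c(OC(C)(C)C)c(CCCCCCCCCCCCCc2cc(O)c(C)c(O)c2)c1O | intermediate
22 | 2-tert-butoxy-3-[13-(5-hydroxy-4-methyl-3,6-dioxocyclohexa-1,4-dien-1-yl)tridecyl]-5-methoxy-6-methylcyclohexa-2,5-diene-1,4-dione | COC1=C(C)C(=O)C(OC(C)(C)C)=C(CCCCCCCCCCCCCC2=CC(=O)C(C)=C(O)C2=O)C1=O | intermediate
23 | 2-(acetyloxy)-3-{13-[5-(acetyloxy)-4-methyl-3,6-dioxocyclohexa-1,4-dien-1-yl]tridecyl}-5-methoxy-6-methylcyclohexa-2,5-diene-1,4-dione | COC1=C(C)C(=O)C(OC(C)=O)=C(CCCCCCCCCCCCCC2=CC(=O)C(C)=C(OC(C)=O)C2=O)C1=O | intermediate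
24 | 3-{13-[2-(acetyloxy)-5-methoxy-4-methyl-3,6-dioxocyclohexa-1,4-dien-1-yl]tridecyl}-6-methylbenzene-1,2,4,5-tetrayl tetraacetate | COC1=C(C)C(=O)C(OC(C)=O)=C(CCCCCCCCCCCCCc2c(OC(C)=O)c(OC(C)=O)c(C)c(OC(C)=O)c2OC(C)=O)C1=O | intermediate
25 | 2-hydroxy-5-methoxy-6-methyl-3-[13-(2,3,5,6-tetrahydroxy-4-methylphenyl)tridecyl]cyclohexa-2,5-diene-1,4-dione | COC1=C(C)C(=O)C(O)=C(CCCCCCCCCCCCCc2c(O)c(O)c(C)c(O)c2O)C1=O | intermediate
26 | 2,5-dihydroxy-3-methyl-6-[13-(2-hydroxy-5-methoxy-4-methyl-3,6-dioxocyclohexa-1,4-dien-1-yl)tridecyl]cyclohexa-2,5-diene-1,4-dione (CNP0107579.0) | COC1=C(C)C(=O)C(O)=C(CCCCCCCCCCCCCC2=C(O)C(=O)C(C)=C(O)C2=O)C1=O | target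

**Step count**

Total steps: 14. Longest linear sequence: 12 steps (steps 1, 2, 3, 5, 6, 7, 9, 10, 11, 12, 13, 14).

**Steps most likely to fail**

1. Step 9. In alkenyllithium 16 lithium and methoxy are trans, so anti-elimination of lithium methoxide to propyne may outrun carbonyl addition, and some addition at the vinylogous ester carbonyl would give the wrong regioisomer. The fallback sets out from 14 and 13 and comes back at 20. The other geometric isomer from the elimination of 14, (Z)-2-bromo-1-methoxyprop-1-ene F1, would be exchanged with t-BuLi at −78 °C to the alkenyllithium F2, in which lithium is cis to methoxy and held by O–Li chelation, so the anti-periplanar elimination path is closed. Addition of F2 to 13 should give the Z-configured carbinol F3. Heating F3 in xylene should open it to dienylketene F4; closure onto the sp-hybridised ketene carbon tolerates the inside methoxy group and leads through 19 to 20.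

2. Step 10. The electron-rich hydroquinone may autoxidise during prolonged heating and isolation, giving mixtures of oxidation states, and some isobutene may be lost thermally. The fallback sets out from 17 and comes back at 21. After the thermolysis the cooled toluene solution would be stirred with Ag2O and K2CO3 so that the ring-expanded product is collected as the air-stable 2-{13-[3,5-bis(benzyloxy)-4-methylphenyl]tridecyl}-3-tert-butoxy-6-methoxy-5-methylcyclohexa-2,5-diene-1,4-dione F5, which can be purified on silica. Hydrogenation of F5 over Pd/C then reduces the quinone and cleaves both benzyl ethers to give 21.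

3. Step 13. Acetate addition to the trisubstituted ring B quinone may be slow, and the forcing acid then needed may degrade the unprotected ring A quinone (cleavage of the methyl vinylogous ester, decomposition). The fallback sets out from 20 and comes back at 26, with ring A masked in its reduced form during all ring B chemistry.
   - Acetylation of 20 (Ac2O, pyridine, DMAP) should give the ring A diacetate F6.
   - Hydrogenolysis over Pd/C should give the resorcinol F7.
   - (KSO3)2NO should oxidise only ring B to the hydroxyquinone F8.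
   - Thiele–Winter acetoxylation under stronger activation (Ac2O, BF3·OEt2) should also replace the aryl tert-butyl ether by acetate and give the heptaacetate F9.
   - Methanolysis with K2CO3 in MeOH should give the heptaphenol F10, which on exposure to air oxidises in both rings to 26; the 1,2,4-trihydroxy pattern of ring A can only give the required 2-hydroxy-1,4-quinone.

**Further compounds**

F1 | step 9 | (Z)-2-bromo-1-methoxyprop-1-ene (bromine cis to methoxy) | CO/C=C(\Br)C
F2 | step 9 | (1-methoxyprop-1-en-2-yl)lithium with lithium cis to methoxy (E by the priority rules) | CO/C=C(\[Li])C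
F3 | step 9 | racemic 2-{13-[3,5-bis(benzyloxy)-4-methylphenyl]tridecyl}-3-tert-butoxy-4-hydroxy-4-[(Z)-1-methoxyprop-1-en-2-yl]cyclobut-2-en-1-one | O=C1C(CCCCCCCCCCCCCc2cc(OCc3ccccc3)c(C)c(OCc3ccccc3)c2)=C(OC(C)(C)C)C1(O)/C(C)=C\OC
F4 | step 9 | (3Z,5Z)-2-{13-[3,5-bis(benzyloxy)-4-methylphenyl]tridecyl}-3-tert-butoxy-4-hydroxy-6-methoxy-5-methylhexa-1,3,5-trien-1-one | O=C=C(CCCCCCCCCCCCCc1cc(OCc2ccccc2)c(C)c(OCc2ccccc2)c1)/C(OC(C)(C)C)=C(/O)\C(C)=C/OC
F5 | step 10 | 2-{13-[3,5-bis(benzyloxy)-4-methylphenyl]tridecyl}-3-tert-butoxy-6-methoxy-5-methylcyclohexa-2,5-diene-1,4-dione | COC1=C(C)C(=O)C(OC(C)(C)C)=C(CCCCCCCCCCCCCc2cc(OCc3ccccc3)c(C)c(OCc3ccccc3)c2)C1=O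
F6 | step 13 | 2-{13-[3,5-bis(benzyloxy)-4-methylphenyl]tridecyl}-3-tert-butoxy-6-methoxy-5-methyl-1,4-phenylene diacetate | COc1c(C)c(OC(C)=O)c(OC(C)(C)C)c(CCCCCCCCCCCCCc2cc(OCc3ccccc3)c(C)c(OCc3ccccc3)c2)c1OC(C)=O
F7 | step 13 | 2-tert-butoxy-3-[13-(3,5-dihydroxy-4-methylphenyl)tridecyl]-5-methoxy-6-methyl-1,4-phenylene diacetate | COc1c(C)c(OC(C)=O)c(OC(C)(C)C)c(CCCCCCCCCCCCCc2cc(O)c(C)c(O)c2)c1OC(C)=O
F8 | step 13 | 2-tert-butoxy-3-[13-(5-hydroxy-4-methyl-3,6-dioxocyclohexa-1,4-dien-1-yl)tridecyl]-5-methoxy-6-methyl-1,4-phenylene diacetate | COc1c(C)c(OC(C)=O)c(OC(C)(C)C)c(CCCCCCCCCCCCCC2=CC(=O)C(C)=C(O)C2=O)c1OC(C)=O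
F9 | step 13 | 3-{13-[2,3,6-tris(acetyloxy)-5-methoxy-4-methylphenyl]tridecyl}-6-methylbenzene-1,2,4,5-tetrayl tetraacetate | COc1c(C)c(OC(C)=O)c(OC(C)=O)c(CCCCCCCCCCCCCc2c(OC(C)=O)c(OC(C)=O)c(C)c(OC(C)=O)c2OC(C)=O)c1OC(C)=O
F10 | step 13 | 3-methyl-6-[13-(2,3,6-trihydroxy-5-methoxy-4-methylphenyl)tridecyl]benzene-1,2,4,5-tetrol | COc1c(C)c(O)c(O)c(CCCCCCCCCCCCCc2c(O)c(O)c(C)c(O)c2O)c1O
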